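The imidazole (ring A) is disconnected at N3–C4, and the carbinol C–O bond on the C4 side chain is traced back to an alkyne. The key step exploits two features: the carbinol carbon is the distal carbon of an aryl alkyne, and C5 of ring A, which carries the 4-methoxybenzyl group, can be an sp3 stereocentre from L-tyrosine until the ring aromatizes. In one operation, silver-catalysed 5-exo-dig hydroamination followed by dioxirane oxygenation closes ring A, installs the hydroxyl group and relays the C5 configuration to the carbinol while C5 becomes aromatic. The precursor is a mono-Teoc N-methyl propargylguanidine with an S propargylic centre.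

Key step: step 7

Remark: the target carbinol is R (O > imidazol-4-yl > aryl > H) and the propargylic centre of the precursor is S, as in L-tyrosine; Teoc (2-(trimethylsilyl)ethoxycarbonyl) is kept as the only guanidine protecting group because the doubly activated carbinol formed in step 7 tolerates neither acid nor hydrogenolysis.

Step 1
Reactants: 1 N-Boc-N-methyl-O-methyl-L-tyrosine
Product: 2 tert-butyl N-[(2S)-1-[methoxy(methyl)amino]-3-(4-methoxyphenyl)-1-oxopropan-2-yl]-N-methylcarbamate (Weinreb amide)
Conditions: MeNHOMe·HCl, EDCI·HCl, HOBt, i-Pr2NEt, CH2Cl2, 0 °C → rt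
Reagents that add atoms: N,O-dimethylhydroxylamine hydrochloride, SMILES CNOC.Cl
Why: Carbodiimide amide coupling to the Weinreb amide; the urethane-protected N-methyl amino acid is not prone to oxazolone formation, so the α-centre should be retained.

Step 2
Reactants: 2 Weinreb amide; 3 dimethyl (1-diazo-2-oxopropyl)phosphonate
Product: 5 tert-butyl N-[(2S)-1-(4-methoxyphenyl)but-3-yn-2-yl]-N-methylcarbamate, via aldehyde 4 (not isolated)
Conditions: i-Bu2AlH, CH2Cl2, −78 °C; then MeOH, K2CO3, 3, −78 °C → rt
Reagents that add atoms: dimethyl (1-diazo-2-oxopropyl)phosphonate (3), SMILES COP(=O)(OC)C(=[N+]=[N-])C(C)=O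
Why: i-Bu2AlH reduces the Weinreb amide to a chelated aluminium hemiaminal that releases aldehyde 4 only on methanolysis, and the Ohira–Bestmann variant of the Seyferth–Gilbert homologation converts it in the same flask into the terminal alkyne; the α-carbon is not a reacting atom and the aldehyde is never isolated, which should limit enolization.

Step 3
Reactants: 5 terminal alkyne; 6 1-iodo-4-methoxybenzene
Product: 7 tert-butyl N-[(2S)-1,4-bis(4-methoxyphenyl)but-3-yn-2-yl]-N-methylcarbamate
Conditions: PdCl2(PPh3)2 (2 mol %), CuI (4 mol %), Et3N, THF, rt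
Reagents that add atoms: 1-iodo-4-methoxybenzene (6), SMILES COc1ccc(I)cc1
Why: Sonogashira coupling (oxidative addition of the aryl iodide to zerovalent palladium formed in the flask, copper acetylide transmetalation, reductive elimination) is reliable for propargylic carbamates and does not touch the stereocentre.

Step 4
Reactants: 7 Boc-protected aryl alkyne
Product: 8 (2S)-1,4-bis(4-methoxyphenyl)-N-methylbut-3-yn-2-amine
Conditions: CF3CO2H, CH2Cl2, 0 °C; then aq NaHCO3
Reagents that add atoms: none
Why: Acidolytic Boc cleavage (loss of the tert-butyl cation, then decarboxylation) at low temperature should leave the aryl alkyne and the propargylic centre untouched, and the free base is liberated on basic work-up.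

Step 5
Reactants: 9 cyanamide; 10 2,5-dioxopyrrolidin-1-yl 2-(trimethylsilyl)ethyl carbonate (Teoc-OSu)
Product: 11 potassium cyano{[2-(trimethylsilyl)ethoxy]carbonyl}azanide (potassium salt of N-Teoc-cyanamide)
Conditions: KOH (2 equiv), H2O/THF, 0 °C → rt; KHSO4 to pH 3, extraction; KOH (1 equiv), MeOH
Reagents that add atoms: Teoc-OSu (10), SMILES C[Si](C)(C)CCOC(=O)ON1C(=O)CCC1=O; potassium hydroxide, SMILES [K+].[OH-]
Why: N-acylation of the cyanamide anion by an active carbonate, the reaction type that gives the benzyloxycarbonyl and tert-butoxycarbonyl cyanamide salts, followed by isolation of the acidic acylcyanamide as its potassium salt.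

Step 6
Reactants: 8 secondary amine; 11 potassium salt of N-Teoc-cyanamide
Product: 13 2-(trimethylsilyl)ethyl N-{N-[(2S)-1,4-bis(4-methoxyphenyl)but-3-yn-2-yl]-N-methylcarbamimidoyl}carbamate, via N-silylcarbodiimide 12 (not isolated)
Conditions: Me3SiCl, MeCN, rt; then aq NaHCO3
Reagents that add atoms: potassium salt of N-Teoc-cyanamide (11), SMILES [K+].N#C[N-]C(=O)OCC[Si](C)(C)C
Why: Chlorosilane-activated acylcyanamide guanylation: the salt and Me3SiCl give the electrophilic N-silylcarbodiimide 12, the hindered secondary amine adds to its central carbon, and aqueous work-up removes silicon to leave a guanidine acylated on one nitrogen only, with the propargylic centre untouched.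

Step 7
Reactants: 13 mono-Teoc propargylguanidine
Product: 16 2-(trimethylsilyl)ethyl N-{4-[(R)-hydroxy(4-methoxyphenyl)methyl]-5-(4-methoxybenzyl)-1-methyl-1H-imidazol-2-yl}carbamate, via Z-ene-guanidine 14 (not isolated), via hydroxy-5H-imidazole 15 (not isolated)
Conditions: AgOTf (10 mol %), CH2Cl2, rt; then NaHCO3, dimethyldioxirane (acetone solution, 1.1 equiv), −78 → −20 °C
Reagents that add atoms: dimethyldioxirane, SMILES CC1(C)OO1
Why: Proposed new method: monovalent silver should activate the aryl alkyne of 13 so that the unacylated guanidine nitrogen adds anti to the metal at the proximal alkyne carbon (5-exo-dig closure of ring A, N3–C4 bond) and protodemetalation leaves the Z ene-guanidine 14 with its C5 stereocentre intact. Dimethyldioxirane added to the same flask should then transfer an oxygen atom to the exocyclic carbon, the nucleophilic terminus of the N3–C4=C enamine unit and the former distal alkyne carbon, giving the carbinol 15 in which C4=N3 is an amidine-type double bond; prototropy of the now activated C5–H to the exocyclic nitrogen aromatizes ring A to 16 and erases the auxiliary centre. The closest known reaction types are the silver-catalysed 5-exo-dig hydroamination of propargylguanidines and the Rubottom-type oxygenation of enol ethers and enamides by peracids or dioxiranes, which have not been merged into an oxygenative aromatization of an ene-guanidine. The single new stereocentre, the carbinol carbon, is controlled by C5: ring A and the Z alkene of 14 are coplanar, the 4-methoxybenzyl group on C5 shields one face, and oxygen delivery to the other face of the 5S, Z intermediate leads to the R configuration. The step needs ring closure by the free nitrogen in the 5-exo mode instead of 6-endo attack at the anisyl-bearing carbon (expected from the soft silver catalyst and from leaving exactly one guanidine nitrogen unacylated), Z geometry (a consequence of anti aminometalation) and oxygen transfer that is faster than prototropic aromatization to the deoxy imidazole. The last point is served by the acylimino (Teoc) group, which holds the exocyclic tautomer, and by adding the buffered oxidant cold and in slight excess only, so that the less electron-rich carbamate-protected product and the anisole rings are not oxidized further.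

Step 8
Reactants: 16 Teoc-protected aminoimidazole carbinol
Product: 17 (R)-[2-amino-5-(4-methoxybenzyl)-1-methyl-1H-imidazol-4-yl](4-methoxyphenyl)methanol
Conditions: Bu4NF, THF, rt → 40 °C
Reagents that add atoms: none
Why: Fluoride-induced fragmentation of the 2-(trimethylsilyl)ethyl carbamate (attack at silicon, loss of ethene, decarboxylation) frees the 2-amine under non-acidic conditions that the ionization-prone carbinol should tolerate.

Step 9
Reactants: 17 aminoimidazole carbinol; 18 1-methylparabanic acid
Product: 22 4-({4-[(R)-hydroxy(4-methoxyphenyl)methyl]-5-(4-methoxybenzyl)-1-methyl-1H-imidazol-2-yl}amino)-1-methyl-1H-imidazole-2,5-dione (target), via silyl imidate 19 (not isolated), via silyl ether amine 20 (not isolated), via silyl ether 21 (not isolated)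
Conditions: N,O-bis(trimethylsilyl)acetamide (BSA), MeCN, rt; then toluene, 100 °C; then MeOH, rt
Reagents that add atoms: 1-methylparabanic acid (18), SMILES CN1C(=O)NC(=O)C1=O
Why: Silyl-transfer condensation of a 2-aminoimidazole with an imide (amidine formation by addition–elimination at C4 of the silyl imidate 19), the standard way of attaching this dehydrohydantoin unit, while the carbinol is masked in the flask as its trimethylsilyl ether and released by methanolysis without involving the stereocentre.

Compound list
1 | N-Boc-N-methyl-O-methyl-L-tyrosine | COc1ccc(C[C@@H](C(=O)O)N(C)C(=O)OC(C)(C)C)cc1 | starting material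
2 | tert-butyl N-[(2S)-1-[methoxy(methyl)amino]-3-(4-methoxyphenyl)-1-oxopropan-2-yl]-N-methylcarbamate | COc1ccc(C[C@@H](C(=O)N(C)OC)N(C)C(=O)OC(C)(C)C)cc1 | intermediate
3 | dimethyl (1-diazo-2-oxopropyl)phosphonate | COP(=O)(OC)C(=[N+]=[N-])C(C)=O | starting material
4 | tert-butyl N-[(2S)-1-(4-methoxyphenyl)-3-oxopropan-2-yl]-N-methylcarbamate | COc1ccc(C[C@@H](C=O)N(C)C(=O)OC(C)(C)C)cc1 | intermediate
5 | tert-butyl N-[(2S)-1-(4-methoxyphenyl)but-3-yn-2-yl]-N-methylcarbamate | COc1ccc(C[C@@H](C#C)N(C)C(=O)OC(C)(C)C)cc1 | intermediate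
6 | 1-iodo-4-methoxybenzene | COc1ccc(I)cc1 | starting material
7 | tert-butyl N-[(2S)-1,4-bis(4-methoxyphenyl)but-3-yn-2-yl]-N-methylcarbamate | COc1ccc(C[C@@H](C#Cc2ccc(OC)cc2)N(C)C(=O)OC(C)(C)C)cc1 | intermediate
8 | (2S)-1,4-bis(4-methoxyphenyl)-N-methylbut-3-yn-2-amine | COc1ccc(C[C@@H](C#Cc2ccc(OC)cc2)NC)cc1 | intermediate
9 | cyanamide | NC#N | starting material
10 | 2,5-dioxopyrrolidin-1-yl 2-(trimethylsilyl)ethyl carbonate (Teoc-OSu) | C[Si](C)(C)CCOC(=O)ON1C(=O)CCC1=O | starting material
11 | potassium cyano{[2-(trimethylsilyl)ethoxy]carbonyl}azanide | [K+].N#C[N-]C(=O)OCC[Si](C)(C)C | intermediate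
12 | 2-(trimethylsilyl)ethyl N-{[(trimethylsilyl)imino]methylidene}carbamate | C[Si](C)(C)CCOC(=O)N=C=N[Si](C)(C)C | intermediate
13 | 2-(trimethylsilyl)ethyl N-{N-[(2S)-1,4-bis(4-methoxyphenyl)but-3-yn-2-yl]-N-methylcarbamimidoyl}carbamate | COc1ccc(C[C@@H](C#Cc2ccc(OC)cc2)N(C)C(=N)NC(=O)OCC[Si](C)(C)C)cc1 | intermediate
14 | 2-(trimethylsilyl)ethyl N-[(4Z,5S)-4-(4-methoxybenzylidene)-5-(4-methoxybenzyl)-1-methylimidazolidin-2-ylidene]carbamate | CN1C(=NC(=O)OCC[Si](C)(C)C)N/C(=C\c2ccc(OC)cc2)[C@@H]1Cc1ccc(OC)cc1 | intermediate
15 | 2-(trimethylsilyl)ethyl N-[(5S)-4-[(R)-hydroxy(4-methoxyphenyl)methyl]-5-(4-methoxybenzyl)-1-methyl-1,5-dihydro-2H-imidazol-2-ylidene]carbamate | CN1C(=NC(=O)OCC[Si](C)(C)C)N=C([C@H](O)c2ccc(OC)cc2)[C@@H]1Cc1ccc(OC)cc1 | intermediate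
16 | 2-(trimethylsilyl)ethyl N-{4-[(R)-hydroxy(4-methoxyphenyl)methyl]-5-(4-methoxybenzyl)-1-methyl-1H-imidazol-2-yl}carbamate | COc1ccc(Cc2c([C@H](O)c3ccc(OC)cc3)nc(NC(=O)OCC[Si](C)(C)C)n2C)cc1 | intermediate
17 | (R)-[2-amino-5-(4-methoxybenzyl)-1-methyl-1H-imidazol-4-yl](4-methoxyphenyl)methanol | COc1ccc(Cc2c([C@H](O)c3ccc(OC)cc3)nc(N)n2C)cc1 | intermediate
18 | 1-methylparabanic acid (1-methylimidazolidine-2,4,5-trione) | CN1C(=O)NC(=O)C1=O | starting material
19 | 1-methyl-4-[(trimethylsilyl)oxy]-1H-imidazole-2,5-dione | CN1C(=O)N=C(O[Si](C)(C)C)C1=O | intermediate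
20 | 4-[(R)-(4-methoxyphenyl)(trimethylsilyloxy)methyl]-5-(4-methoxybenzyl)-1-methyl-1H-imidazol-2-amine | COc1ccc(Cc2c([C@H](O[Si](C)(C)C)c3ccc(OC)cc3)nc(N)n2C)cc1 | intermediate
21 | 4-({4-[(R)-(4-methoxyphenyl)(trimethylsilyloxy)methyl]-5-(4-methoxybenzyl)-1-methyl-1H-imidazol-2-yl}amino)-1-methyl-1H-imidazole-2,5-dione | COc1ccc(Cc2c([C@H](O[Si](C)(C)C)c3ccc(OC)cc3)nc(NC3=NC(=O)N(C)C3=O)n2C)cc1 | intermediate
22 | 4-({4-[(R)-hydroxy(4-methoxyphenyl)methyl]-5-(4-methoxybenzyl)-1-methyl-1H-imidazol-2-yl}amino)-1-methyl-1H-imidazole-2,5-dione (CNP0288484.1) | COc1ccc(Cc2c([C@H](O)c3ccc(OC)cc3)nc(NC3=NC(=O)N(C)C3=O)n2C)cc1 | target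

Total steps: 9. Longest linear sequence: 8 steps (1–4 and 6–9); step 5 is a one-step side branch.

Steps most likely to fail

Step 7 (proposed new method). Three processes could defeat it: prototropic aromatization of the ene-guanidine may outrun oxygen transfer, oxygen may be delivered to both faces of the exocyclic alkene, or the electron-rich product may be oxidized further. The fallback uses known reactions only, sets out from alkyne 7 and comes back to the route at amine 17. Buffered permanganate oxidation (KMnO4, NaHCO3, MgSO4, acetone/H2O) of the alkyne would give the 1,2-diketone tert-butyl N-[(2S)-1,4-bis(4-methoxyphenyl)-3,4-dioxobutan-2-yl]-N-methylcarbamate F1. HCl in dioxane would remove the Boc group to give (3S)-1,4-bis(4-methoxyphenyl)-3-(methylamino)butane-1,2-dione hydrochloride F2. This would be condensed at once with cyanamide in aqueous ethanol at pH 4–5 and 80 °C, the classical 2-aminoimidazole synthesis from an α-amino ketone, to give [2-amino-5-(4-methoxybenzyl)-1-methyl-1H-imidazol-4-yl](4-methoxyphenyl)methanone F3. Corey–Bakshi–Shibata reduction of F3 would then give 17, with borane in excess to cover complexation by the aminoimidazole and the antipode of the oxazaborolidine fixed by a trial reduction and stereochemical correlation. In this variant the carbinol is set by the catalyst and the tyrosine centre is not used.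

Step 2. The transient α-amino aldehyde may enolize in the basic methanolic medium of the alkynylation, eroding the configuration that step 7 later relays. The fallback sets out from Weinreb amide 2 and comes back at alkyne 5 by a Corey–Fuchs sequence that avoids basic protic conditions. LiAlH4 in THF at 0 °C would give aldehyde 4, used crude. Ramirez olefination (CBr4, PPh3, Et3N, CH2Cl2, 0 °C) would give tert-butyl N-[(2S)-4,4-dibromo-1-(4-methoxyphenyl)but-3-en-2-yl]-N-methylcarbamate F4. n-BuLi (2.2 equiv, THF, −78 °C) would then convert F4 into 5 by elimination, bromine–lithium exchange and Fritsch–Buttenberg–Wiechell rearrangement.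

Step 9. The carbinol carbon is flanked by the 2-aminoimidazole and the 4-methoxyphenyl ring, and it may ionize or be substituted while its labile trimethylsilyl ether exchanges under the hot silyl-transfer conditions, with loss of configuration. The fallback sets out from amine 17 and comes back at target 22 with a persistent protecting group. TBSCl, imidazole and DMF would give 4-[(R)-[tert-butyl(dimethyl)silyl]oxy(4-methoxyphenyl)methyl]-5-(4-methoxybenzyl)-1-methyl-1H-imidazol-2-amine F5. Condensation with 18 and BSA as in step 9 would give 4-({4-[(R)-[tert-butyl(dimethyl)silyl]oxy(4-methoxyphenyl)methyl]-5-(4-methoxybenzyl)-1-methyl-1H-imidazol-2-yl}amino)-1-methyl-1H-imidazole-2,5-dione F6. Bu4NF buffered with AcOH in THF at 0 °C would then release 22.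

Further compounds
F1 | step 7 | tert-butyl N-[(2S)-1,4-bis(4-methoxyphenyl)-3,4-dioxobutan-2-yl]-N-methylcarbamate | COc1ccc(C[C@@H](C(=O)C(=O)c2ccc(OC)cc2)N(C)C(=O)OC(C)(C)C)cc1
F2 | step 7 | (3S)-1,4-bis(4-methoxyphenyl)-3-(methylamino)butane-1,2-dione hydrochloride | COc1ccc(C[C@@H](C(=O)C(=O)c2ccc(OC)cc2)NC)cc1.Cl
F3 | step 7 | [2-amino-5-(4-methoxybenzyl)-1-methyl-1H-imidazol-4-yl](4-methoxyphenyl)methanone | COc1ccc(Cc2c(C(=O)c3ccc(OC)cc3)nc(N)n2C)cc1
F4 | step 2 | tert-butyl N-[(2S)-4,4-dibromo-1-(4-methoxyphenyl)but-3-en-2-yl]-N-methylcarbamate | COc1ccc(C[C@@H](C=C(Br)Br)N(C)C(=O)OC(C)(C)C)cc1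
F5 | step 9 | 4-[(R)-[tert-butyl(dimethyl)silyl]oxy(4-methoxyphenyl)methyl]-5-(4-methoxybenzyl)-1-methyl-1H-imidazol-2-amine | COc1ccc(Cc2c([C@H](O[Si](C)(C)C(C)(C)C)c3ccc(OC)cc3)nc(N)n2C)cc1
F6 | step 9 | 4-({4-[(R)-[tert-butyl(dimethyl)silyl]oxy(4-methoxyphenyl)methyl]-5-(4-methoxybenzyl)-1-methyl-1H-imidazol-2-yl}amino)-1-methyl-1H-imidazole-2,5-dione | COc1ccc(Cc2c([C@H](O[Si](C)(C)C(C)(C)C)c3ccc(OC)cc3)nc(NC3=NC(=O)N(C)C3=O)n2C)cc1
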